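**Plan**

- Retrosynthesis: the five O–benzyl bonds and a C3''–Br bond are cut last (one hydrogenolysis). Ring C is then cut at C1''–C6'' and C2''–C3''. Next come the ester between the ring B carboxyl and O4'' (a pyrone enol ester), the ester between the ring A carboxyl and O4', the 2'-O–CH3 bond and the C5–O bond of ring A.
- Enabling feature: ring C (C1''–C6''), a 2-hydroxy-6-methylbenzoic acid acylated on O4'', is a masked 4-acyloxy-6-methyl-2-pyrone. Pyrone C3, C4–O, C5 and C6–CH3 become C3'', C4''–O, C5'' and C6''–CH3. C1'' (with its carboxyl) and C2'' (with its oxygen) come from a malonate ketene acetal, and pyrone C2/O1 leave as CO2. A bromine on pyrone C3 is added to activate the diene and is removed together with the benzyl groups.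
- Forward: orcinol is formylated. Ring A is oxygenated at C5, benzylated and oxidised to the acid, then esterified onto O4' of the ring B aldehyde. O2' is methylated and the aldehyde oxidised to the A–B acid, which acylates 3-bromo-4-hydroxy-6-methyl-2-pyrone. Ring C is built last by cycloaddition, loss of CO2 and aromatization, and hydrogenolysis frees the target.
- Stereochemistry: the target has no stereocentre and no stereogenic double bond; the sp3 centres of the cycloadduct are transient.

Key step: step 11

Remark: position labels are unprimed for ring A, primed for ring B and double-primed for ring C. The silyl ketene acetal is used as the alkene-isomer mixture in which it forms, because the alkene geometry is lost on aromatization.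

**Route**

Step 1
Reactants: 1 orcinol (5-methylbenzene-1,3-diol)
Product: 3 2,4-dihydroxy-6-methylbenzaldehyde, via iminium chloride 2 (not isolated)
Conditions: POCl3, DMF, 0 °C to rt; then H2O, 50 °C
Reagents that add atoms: N,N-dimethylformamide, CN(C)C=O; water, O
Why: Vilsmeier–Haack formylation of the resorcinol ring should go to the position ortho to one hydroxyl and para to the other, next to the methyl group, and hydrolysis of the iminium salt frees the aldehyde.

Step 2
Reactants: 3 2,4-dihydroxy-6-methylbenzaldehyde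
Product: 5 2,4,5-trihydroxy-6-methylbenzaldehyde, via aryl sulfate 4 (not isolated)
Conditions: K2S2O8, aq KOH, 0 °C to rt; then aq HCl, 80 °C, N2
Reagents that add atoms: potassium peroxodisulfate K2S2O8, [K+].[K+].[O-]S(=O)(=O)OOS(=O)(=O)[O-]
Why: Elbs persulfate oxidation, in which the phenolate attacks the peroxide oxygen through the only free position para to a hydroxyl (C5, para to the 2-oxygen) and acid hydrolysis of the aryl sulfate gives the hydroquinone.

Step 3
Reactants: 5 2,4,5-trihydroxy-6-methylbenzaldehyde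
Product: 6 2,4,5-tris(benzyloxy)-6-methylbenzaldehyde
Conditions: BnBr, K2CO3, DMF, 60 °C, N2
Reagents that add atoms: benzyl bromide, BrCc1ccccc1
Why: Williamson etherification in warm DMF should alkylate all three phenols, including the hydrogen-bonded 2-hydroxyl, while the inert atmosphere protects the air-sensitive hydroxyhydroquinone until it is capped.

Step 4
Reactants: 6 2,4,5-tris(benzyloxy)-6-methylbenzaldehyde
Product: 7 2,4,5-tris(benzyloxy)-6-methylbenzoic acid
Conditions: NaClO2, NaH2PO4, 2-methyl-2-butene, t-BuOH–THF–H2O, rt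
Reagents that add atoms: sodium chlorite NaClO2, [Na+].[O-]Cl=O
Why: Pinnick oxidation converts the hindered aldehyde into the acid under buffered conditions, and the alkene scavenger removes HOCl before it can chlorinate the electron-rich ring.

Step 5
Reactants: 7 2,4,5-tris(benzyloxy)-6-methylbenzoic acid; 3 2,4-dihydroxy-6-methylbenzaldehyde
Product: 9 4-formyl-3-hydroxy-5-methylphenyl 2,4,5-tris(benzyloxy)-6-methylbenzoate, via mixed anhydride 8 (not isolated)
Conditions: (CF3CO)2O, toluene, rt
Reagents that add atoms: none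
Why: Trifluoroacetic-anhydride-mediated esterification (the classical depside condensation) should acylate only the free 4-hydroxyl, because the 2-hydroxyl is locked in a hydrogen bond to the formyl group.

Step 6
Reactants: 9 4-formyl-3-hydroxy-5-methylphenyl 2,4,5-tris(benzyloxy)-6-methylbenzoate
Product: 10 4-formyl-3-methoxy-5-methylphenyl 2,4,5-tris(benzyloxy)-6-methylbenzoate
Conditions: MeI, K2CO3, DMF, rt
Reagents that add atoms: iodomethane, CI
Why: Williamson O-methylation of the chelated phenol should leave the aryl ester intact, since its carbonyl is shielded by two ortho substituents and the phenoxide sits meta to it and cannot reach it intramolecularly.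

Step 7
Reactants: 10 4-formyl-3-methoxy-5-methylphenyl 2,4,5-tris(benzyloxy)-6-methylbenzoate
Product: 11 2-methoxy-6-methyl-4-{[2,4,5-tris(benzyloxy)-6-methylbenzoyl]oxy}benzoic acid
Conditions: NaClO2, NaH2PO4, 2-methyl-2-butene, t-BuOH–THF–H2O, rt
Reagents that add atoms: sodium chlorite NaClO2, [Na+].[O-]Cl=O
Why: Pinnick oxidation is mildly acidic and non-nucleophilic, so the aryl ester and the benzyl ethers should survive while the aldehyde becomes the carboxylic acid.

Step 8
Reactants: 12 4-hydroxy-6-methyl-2H-pyran-2-one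
Product: 13 3-bromo-4-hydroxy-6-methyl-2H-pyran-2-one
Conditions: NBS, CH2Cl2, rt, dark
Reagents that add atoms: N-bromosuccinimide, O=C1CCC(=O)N1Br
Why: Electrophilic bromination of the cyclic beta-keto-lactone enol occurs at C3, the carbon between the lactone carbonyl and the enol oxygen, and exclusion of light avoids radical bromination of the methyl group.

Step 9
Reactants: 11 2-methoxy-6-methyl-4-{[2,4,5-tris(benzyloxy)-6-methylbenzoyl]oxy}benzoic acid; 13 3-bromo-4-hydroxy-6-methyl-2H-pyran-2-one
Product: 15 3-bromo-6-methyl-2-oxo-2H-pyran-4-yl 2-methoxy-6-methyl-4-{[2,4,5-tris(benzyloxy)-6-methylbenzoyl]oxy}benzoate, via acid chloride 14 (not isolated)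
Conditions: (COCl)2, cat. DMF, CH2Cl2, 0 °C to rt, evaporate; then 13, Et3N, CH2Cl2, 0 °C
Reagents that add atoms: none
Why: Acid chloride formation followed by O-acylation of the acidic pyrone enol (as in mixed-anhydride formation from a hindered aroyl chloride and a carboxylate) should give the 4-O-acyl 2-pyrone, with the C3 bromine blocking the acyl shift to carbon that 4-acyloxypyrones otherwise undergo.

Step 10
Reactants: 16 dibenzyl malonate
Product: 17 benzyl 3-(benzyloxy)-3-[(trimethylsilyl)oxy]prop-2-enoate
Conditions: Me3SiOTf, Et3N, Et2O, 0 °C to rt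
Reagents that add atoms: trimethylsilyl trifluoromethanesulfonate, C[Si](C)(C)OS(=O)(=O)C(F)(F)F
Why: Soft enolization and O-silylation of a malonate with a silyl triflate and an amine base gives the silyl ketene acetal, which is freed from the ammonium triflate and used without chromatography.

Step 11
Reactants: 15 3-bromo-6-methyl-2-oxo-2H-pyran-4-yl 2-methoxy-6-methyl-4-{[2,4,5-tris(benzyloxy)-6-methylbenzoyl]oxy}benzoate; 17 benzyl 3-(benzyloxy)-3-[(trimethylsilyl)oxy]prop-2-enoate
Product: 20 benzyl 2-(benzyloxy)-3-bromo-6-methyl-4-({2-methoxy-6-methyl-4-[(2,4,5-tris(benzyloxy)-6-methylbenzoyl)oxy]benzoyl}oxy)benzoate, via bicyclic lactone 18 (not isolated), via cyclohexadiene 19 (not isolated)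
Conditions: 17 (4 equiv), 2,6-di-tert-butylpyridine (0.1 equiv), toluene, sealed tube, 110 to 130 °C
Reagents that add atoms: none
Why: Proposed new method: the pyrone serves as the diene (C3 to C6) in a polarized, inverse-electron-demand Diels–Alder reaction in which the nucleophilic CH carbon of 17 bonds to C6 and the benzyloxy(silyloxy) carbon to C3, either in concert or by 1,6-addition followed by 6-exo-trig closure of the C3 bromo-dienolate onto the silyloxycarbenium carbon, so that the carbocycle of ring C is closed by an intermolecular [4+2] annulation to give lactone 18; retro-[4+2] loss of CO2 then gives diene 19, which aromatizes by 1,2-elimination of trimethylsilanol across C1''–C2''. The closest known reaction type is the Diels–Alder reaction of 3-bromo-2-pyrones and of 2-pyrones bearing an acceptor at C3 or C5 with vinyl ethers and ketene acetals, followed by loss of CO2 and of an alcohol to give alkoxyarenes; a 4-acyloxy-3-bromo-6-methylpyrone has not been paired with a push–pull, malonate-derived ketene acetal. The four sp3 centres of 18 are transient and no stereocentre survives aromatization, so endo/exo and facial selectivity do not matter. The step needs regioselectivity (ester-bearing carbon to C6, acetal carbon to C3) and chemoselectivity (cycloaddition faster than acyl transfer from the enol ester or addition–elimination at C4): the first should follow from matched polarity, C6 being the vinylogous electrophilic terminus of the lactone and C3 carrying the bromine that lowers the diene LUMO and stabilizes negative charge building up there, and the second from neutral, Lewis-acid-free, non-nucleophilic conditions together with the two ortho substituents that shield each aryl ester carbonyl. If benzyl alcohol were lost in place of silanol, the resulting aryl silyl ether would lead to the same final product.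

Step 12
Reactants: 20 benzyl 2-(benzyloxy)-3-bromo-6-methyl-4-({2-methoxy-6-methyl-4-[(2,4,5-tris(benzyloxy)-6-methylbenzoyl)oxy]benzoyl}oxy)benzoate
Product: 21 target
Conditions: H2 (1 atm), 10% Pd/C, NaOAc (1 equiv), THF–MeOH, rt
Reagents that add atoms: none
Why: Catalytic hydrogenolysis should cleave the four benzyl ethers and the benzyl ester and also remove the aryl bromide by hydrodehalogenation, with acetate taking up the HBr, while the two hindered aryl esters and the methyl ether are not reducible under these conditions.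

**Compound list**

1 | orcinol (5-methylbenzene-1,3-diol) | Cc1cc(O)cc(O)c1 | starting material
2 | N-[(2,4-dihydroxy-6-methylphenyl)methylidene]-N-methylmethanaminium chloride | C[N+](C)=Cc1c(C)cc(O)cc1O.[Cl-] | intermediate
3 | 2,4-dihydroxy-6-methylbenzaldehyde | Cc1cc(O)cc(O)c1C=O | intermediate
4 | potassium 3-formyl-4,6-dihydroxy-2-methylphenyl sulfate | Cc1c(C=O)c(O)cc(O)c1OS(=O)(=O)[O-].[K+] | intermediate
5 | 2,4,5-trihydroxy-6-methylbenzaldehyde | Cc1c(O)c(O)cc(O)c1C=O | intermediate
6 | 2,4,5-tris(benzyloxy)-6-methylbenzaldehyde | Cc1c(OCc2ccccc2)c(OCc2ccccc2)cc(OCc2ccccc2)c1C=O | intermediate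
7 | 2,4,5-tris(benzyloxy)-6-methylbenzoic acid | Cc1c(OCc2ccccc2)c(OCc2ccccc2)cc(OCc2ccccc2)c1C(=O)O | intermediate
8 | 2,4,5-tris(benzyloxy)-6-methylbenzoic trifluoroacetic anhydride | Cc1c(OCc2ccccc2)c(OCc2ccccc2)cc(OCc2ccccc2)c1C(=O)OC(=O)C(F)(F)F | intermediate
9 | 4-formyl-3-hydroxy-5-methylphenyl 2,4,5-tris(benzyloxy)-6-methylbenzoate | Oc1cc(OC(=O)c2c(OCc3ccccc3)cc(OCc3ccccc3)c(OCc3ccccc3)c2C)cc(C)c1C=O | intermediate
10 | 4-formyl-3-methoxy-5-methylphenyl 2,4,5-tris(benzyloxy)-6-methylbenzoate | COc1cc(OC(=O)c2c(OCc3ccccc3)cc(OCc3ccccc3)c(OCc3ccccc3)c2C)cc(C)c1C=O | intermediate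
11 | 2-methoxy-6-methyl-4-{[2,4,5-tris(benzyloxy)-6-methylbenzoyl]oxy}benzoic acid | COc1cc(OC(=O)c2c(OCc3ccccc3)cc(OCc3ccccc3)c(OCc3ccccc3)c2C)cc(C)c1C(=O)O | intermediate
12 | 4-hydroxy-6-methyl-2H-pyran-2-one | Cc1cc(O)cc(=O)o1 | starting material
13 | 3-bromo-4-hydroxy-6-methyl-2H-pyran-2-one | Cc1cc(O)c(Br)c(=O)o1 | intermediate
14 | 2-methoxy-6-methyl-4-{[2,4,5-tris(benzyloxy)-6-methylbenzoyl]oxy}benzoyl chloride | COc1cc(OC(=O)c2c(OCc3ccccc3)cc(OCc3ccccc3)c(OCc3ccccc3)c2C)cc(C)c1C(Cl)=O | intermediate
15 | 3-bromo-6-methyl-2-oxo-2H-pyran-4-yl 2-methoxy-6-methyl-4-{[2,4,5-tris(benzyloxy)-6-methylbenzoyl]oxy}benzoate | COc1cc(OC(=O)c2c(OCc3ccccc3)cc(OCc3ccccc3)c(OCc3ccccc3)c2C)cc(C)c1C(=O)Oc1cc(C)oc(=O)c1Br | intermediate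
16 | dibenzyl malonate (dibenzyl propanedioate) | O=C(CC(=O)OCc1ccccc1)OCc1ccccc1 | starting material
17 | benzyl 3-(benzyloxy)-3-[(trimethylsilyl)oxy]prop-2-enoate (either alkene isomer) | C[Si](C)(C)OC(OCc1ccccc1)=CC(=O)OCc1ccccc1 | intermediate
18 | benzyl 5-(benzyloxy)-4-bromo-8-({2-methoxy-6-methyl-4-[(2,4,5-tris(benzyloxy)-6-methylbenzoyl)oxy]benzoyl}oxy)-1-methyl-3-oxo-5-[(trimethylsilyl)oxy]-2-oxabicyclo[2.2.2]oct-7-ene-6-carboxylate (transient racemic diastereomer mixture, no configuration defined) | COc1cc(OC(=O)c2c(OCc3ccccc3)cc(OCc3ccccc3)c(OCc3ccccc3)c2C)cc(C)c1C(=O)OC1=CC2(C)OC(=O)C1(Br)C(OCc1ccccc1)(O[Si](C)(C)C)C2C(=O)OCc1ccccc1 | intermediate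
19 | benzyl 2-(benzyloxy)-3-bromo-4-({2-methoxy-6-methyl-4-[(2,4,5-tris(benzyloxy)-6-methylbenzoyl)oxy]benzoyl}oxy)-6-methyl-2-[(trimethylsilyl)oxy]cyclohexa-3,5-diene-1-carboxylate (transient racemic diastereomer mixture, no configuration defined) | COc1cc(OC(=O)c2c(OCc3ccccc3)cc(OCc3ccccc3)c(OCc3ccccc3)c2C)cc(C)c1C(=O)OC1=C(Br)C(OCc2ccccc2)(O[Si](C)(C)C)C(C(=O)OCc2ccccc2)C(C)=C1 | intermediate
20 | benzyl 2-(benzyloxy)-3-bromo-6-methyl-4-({2-methoxy-6-methyl-4-[(2,4,5-tris(benzyloxy)-6-methylbenzoyl)oxy]benzoyl}oxy)benzoate | COc1cc(OC(=O)c2c(OCc3ccccc3)cc(OCc3ccccc3)c(OCc3ccccc3)c2C)cc(C)c1C(=O)Oc1cc(C)c(C(=O)OCc2ccccc2)c(OCc2ccccc2)c1Br | intermediate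
21 | 2-hydroxy-6-methyl-4-({2-methoxy-6-methyl-4-[(2,4,5-trihydroxy-6-methylbenzoyl)oxy]benzoyl}oxy)benzoic acid | COc1cc(OC(=O)c2c(O)cc(O)c(O)c2C)cc(C)c1C(=O)Oc1cc(C)c(C(=O)O)c(O)c1 | target

**Step count**

Total: 12 steps. Longest linear sequence: 10 steps (steps 1, 2, 3, 4, 5, 6, 7, 9, 11, 12, from orcinol).

**Steps most likely to fail**

1. Step 11 (Proposed new method). The cycloaddition may be slower than the processes the enol ester undergoes at the same temperature: acyl transfer to the ketene acetal, attack at C4 with loss of the aroyloxy group, or silyl transfer after the first C–C bond so that the ring never closes. Thermal O-to-C silyl migration in the ketene acetal would also remove the dienophile. The fallback uses known chemistry, sets out from acid 11 and takes ring C from orsellinic acid instead of the pyrone. Commercial orsellinic acid is benzylated on the carboxyl (BnBr, KHCO3, DMF) to benzyl 2,4-dihydroxy-6-methylbenzoate F1. Acid 11 is activated with (CF3CO)2O in toluene as its mixed trifluoroacetic anhydride F2, which should acylate only the non-chelated 4-hydroxyl of F1 to give the tetra-O-benzyl tridepside benzyl ester F3. Hydrogenolysis of F3 (H2, Pd/C, THF–MeOH) removes the three benzyl ethers and the benzyl ester and rejoins the route at 21.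

2. Step 9. O-Acylation of the weakly nucleophilic, bromine-flanked pyronate by a di-ortho-substituted acid chloride may be sluggish, and the product, a vinylogous mixed anhydride, may hydrolyse or transfer its acyl group during isolation. The fallback sets out from acid chloride 14 (made from 11 as in step 9) and pyrone 12, and gives up the bromine. The more nucleophilic and less hindered 12 is O-acylated (Et3N, CH2Cl2, 0 °C, no acyl-transfer catalyst, so that the shift to C3 is avoided) to the bromine-free pyrone ester F4. The lost activation is replaced by pressure: F4 and 17 at about 12 kbar in CH2Cl2 should give bicyclic lactone F5, which on heating in toluene should pass through cyclohexadiene F6 to the penta-O-benzyl tridepside F7. Hydrogenolysis of F7 rejoins the route at 21. This fallback still relies on the untested cycloaddition, now with the weaker diene.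

3. Step 2. The Elbs oxidation may stop at low conversion, because persulfate is consumed unproductively, and the hydroxyhydroquinone may be over-oxidised in the alkaline medium or lost during hydrolysis. The fallback sets out from orcinol 1 and introduces the extra oxygen before the formyl group. Teuber oxidation of 1 with potassium nitrosodisulfonate (KSO3)2NO gives 2-hydroxy-6-methyl-1,4-benzoquinone F8. Reduction with Na2S2O4 gives 6-methylbenzene-1,2,4-triol F9, and benzylation (BnBr, K2CO3, DMF) gives 1,2,5-tris(benzyloxy)-3-methylbenzene F10. Vilsmeier–Haack formylation (POCl3, DMF) is expected at C4, the position para to the 1-benzyloxy group and flanked by the methyl group in place of two benzyloxy groups. It proceeds through the iminium chloride F11 and its hydrolysis rejoins the route at 6.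

**Further compounds**

F1 | step 11 | benzyl 2,4-dihydroxy-6-methylbenzoate | Cc1cc(O)cc(O)c1C(=O)OCc1ccccc1
F2 | step 11 | 2-methoxy-6-methyl-4-{[2,4,5-tris(benzyloxy)-6-methylbenzoyl]oxy}benzoic trifluoroacetic anhydride | COc1cc(OC(=O)c2c(OCc3ccccc3)cc(OCc3ccccc3)c(OCc3ccccc3)c2C)cc(C)c1C(=O)OC(=O)C(F)(F)F
F3 | step 11 | benzyl 2-hydroxy-6-methyl-4-({2-methoxy-6-methyl-4-[(2,4,5-tris(benzyloxy)-6-methylbenzoyl)oxy]benzoyl}oxy)benzoate | COc1cc(OC(=O)c2c(OCc3ccccc3)cc(OCc3ccccc3)c(OCc3ccccc3)c2C)cc(C)c1C(=O)Oc1cc(C)c(C(=O)OCc2ccccc2)c(O)c1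
F4 | step 9 | 6-methyl-2-oxo-2H-pyran-4-yl 2-methoxy-6-methyl-4-{[2,4,5-tris(benzyloxy)-6-methylbenzoyl]oxy}benzoate | COc1cc(OC(=O)c2c(OCc3ccccc3)cc(OCc3ccccc3)c(OCc3ccccc3)c2C)cc(C)c1C(=O)Oc1cc(C)oc(=O)c1
F5 | step 9 | benzyl 5-(benzyloxy)-8-({2-methoxy-6-methyl-4-[(2,4,5-tris(benzyloxy)-6-methylbenzoyl)oxy]benzoyl}oxy)-1-methyl-3-oxo-5-[(trimethylsilyl)oxy]-2-oxabicyclo[2.2.2]oct-7-ene-6-carboxylate (racemic diastereomer mixture) | COc1cc(OC(=O)c2c(OCc3ccccc3)cc(OCc3ccccc3)c(OCc3ccccc3)c2C)cc(C)c1C(=O)OC1=CC2(C)OC(=O)C1C(OCc1ccccc1)(O[Si](C)(C)C)C2C(=O)OCc1ccccc1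
F6 | step 9 | benzyl 2-(benzyloxy)-4-({2-methoxy-6-methyl-4-[(2,4,5-tris(benzyloxy)-6-methylbenzoyl)oxy]benzoyl}oxy)-6-methyl-2-[(trimethylsilyl)oxy]cyclohexa-3,5-diene-1-carboxylate (racemic diastereomer mixture) | COc1cc(OC(=O)c2c(OCc3ccccc3)cc(OCc3ccccc3)c(OCc3ccccc3)c2C)cc(C)c1C(=O)OC1=CC(OCc2ccccc2)(O[Si](C)(C)C)C(C(=O)OCc2ccccc2)C(C)=C1
F7 | step 9 | benzyl 2-(benzyloxy)-6-methyl-4-({2-methoxy-6-methyl-4-[(2,4,5-tris(benzyloxy)-6-methylbenzoyl)oxy]benzoyl}oxy)benzoate | COc1cc(OC(=O)c2c(OCc3ccccc3)cc(OCc3ccccc3)c(OCc3ccccc3)c2C)cc(C)c1C(=O)Oc1cc(C)c(C(=O)OCc2ccccc2)c(OCc2ccccc2)c1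
F8 | step 2 | 2-hydroxy-6-methyl-1,4-benzoquinone | CC1=CC(=O)C=C(O)C1=O
F9 | step 2 | 6-methylbenzene-1,2,4-triol | Cc1cc(O)cc(O)c1O
F10 | step 2 | 1,2,5-tris(benzyloxy)-3-methylbenzene | Cc1cc(OCc2ccccc2)cc(OCc2ccccc2)c1OCc1ccccc1
F11 | step 2 | N-{[2,4,5-tris(benzyloxy)-6-methylphenyl]methylidene}-N-methylmethanaminium chloride | C[N+](C)=Cc1c(C)c(OCc2ccccc2)c(OCc2ccccc2)cc1OCc1ccccc1.[Cl-]
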